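The runs were generated by integration with made-up constants, noise included.

Time counts in these flasks as a product with concentration, so a run at another charge can stand in for a run not yet made.

| setting | theta | alpha | Wednesday's | Tuesday's |
|---|---|---|---|---|
| first end groups | 0.013 M | 0.028 M | 0.019 M | 0.019 M |
| second end groups | 1.1 equiv | 1.1 equiv | 1.10 equiv | 1.10 equiv |
| remark | run made earlier | run made earlier |  |  |
| time |  |  | 5.0 min | 2.5 min |

| run | time / min | links / % | first end groups / % |
|---|---|---|---|
| theta | 0.417 | 37.9 | 62.3 |
| theta | 0.667 | 50.2 | 50.7 |
| theta | 1.00 | 59.8 | 40.3 |
| theta | 2.00 | 76.3 | 23.9 |
| theta | 3.00 | 83.7 | 16.9 |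
| theta | 5.00 | 90.3 | 10.0 |
| alpha | 0.833 | 74.3 | 25.9 |
| alpha | 1.50 | 85.0 | 14.8 |
| alpha | 2.50 | 90.8 | 9.1 |
| alpha | 3.00 | 92.7 | 7.3 |
| alpha | 4.00 | 94.4 | 6.0 |
| alpha | 5.00 | 95.5 | 4.3 |

(readings scatter by 0.3 percentage points)

- each molecule carries two end groups: a chain counts once for every two ends that are left, dead ends included; the units are half of the end groups of the two monomers charged
- the numbers in the tables scatter by 0.3 percentage points (one standard deviation)
- reactions considered so far: first end groups + second end groups <-> links + by-product

1. which of the two ends with the longer chains by the average number of monomer units in a chain (unreacted monomers counted as chains of one) ("neither" if they lie within 10 %) (Wednesday's / Tuesday's / neither)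
2. average number of monomer units in a chain (unreacted monomers counted as chains of one) at the end, Wednesday's
3. average number of monomer units in a chain (unreacted monomers counted as chains of one) at the end, Tuesday's

The reaction takes two species and gives two, so at fixed equivalents and fixed temperature, forward and back terms both scale with the square of the charge. The fraction of first end groups left, a, then follows one curve against the dose. Wednesday's flask stands at 0.0950 M·min and Tuesday's at 0.04750 M·min, the dose being the starting c(first end groups) times the time. First end groups are the limiting reagent, and length is both charges over the ends left, the second ends left being a plus the excess.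

Two alpha readings enclose Wednesday's dose, at 0.0840 M·min and 0.112 M·min, with a of 7.3 % and 6.0 %. These readings, which carry their scatter, therefore put the length between 8.54 and 9.55. For Tuesday's flask, the alpha reading at 0.0420 M·min and the theta reading at 0.0650 M·min give a of 14.8 % and 10.0 %, which with the same scatter put the length between 5.30 and 7.00. The lower bound for Wednesday's flask stands 22.0 % above the upper bound for Tuesday's, beyond the margin of 10 %.

My own tightening takes the reciprocal of a as straight across each gap. That gives a of 6.73 % and length 8.95 for Wednesday's flask, and a of 13.3 % and length 5.75 for Tuesday's.

The forecast, on the ground that “With equal molecularity, conversion depends only on k·A₀·t, so the earlier runs can be read across”, says Wednesday's, with 9 and 5.8. Both values lie inside the brackets.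

The simulation gives Wednesday's, with 9.18 against 5.66.

    first end groups + second end groups ⇌ links + by-product (K = 280, k = 1.65 /M/s)

Wednesday's flask keeps 6.4 % of its first end groups and 15 % of its second end groups at 5.00 min. The reading of Wednesday's flask at 80 s has a dose of 0.0253 M·min, between the alpha reading at 0.0233 M·min with 25.9 % left and the theta reading at 0.0260 M·min with 23.9 % left. That reading holds 24.4 % of first end groups, at length 3.58.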